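**Strategy.** Everything rests on the C8–C15 bond of ring D (C8, C14, C13, C16, C15). C8 is the α-carbon of the C7 lactone and is bonded to C14, so a C8 radical can take the acyl carbon C15 from C14 if C15 first sits in a cyclobutanone (C13, C14, C15, C16) cis-fused to ring C. This one-carbon ring expansion (Dowd–Beckwith shift) gives in one operation the cyclopentanone, the bicyclo[3.2.1]octane and the quaternary C8 with its ketone and lactone carbonyls. The precursor is an α-chloro spiro-δ-lactone on a complete ring A, made by an intramolecular Diels–Alder reaction of a pentadienoate and a keteniminium [2+2] cycloaddition.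

Key step: step 19

Remarks on the chemistry and assumptions:
- Locants are those of the ent-kaurane skeleton: C1–C5 and C10 form ring A, C6 is the CH2OAc carbon on C5, C7 the lactone carbonyl, C15 the ketone, C16/C17 the methylene unit, C18 the methyl and C19 the CH2O group on C4, C20 the lactone OCH2. α is the ring A face that carries C20.
- The TADDOL enantiomer in step 1 is chosen to deliver (R)-5.
- Compounds 9 and 10 are drawn as the C10 epimer that lactonises (C10 is enolisable). Compound 22 is drawn as one C8 epimer (both converge in step 17). Compound 28 is a mixture of C16 epimers.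

Step 1
Reactants: 1 (E)-3-(tert-butyldimethylsilyloxy)-N,N-dimethylbuta-1,3-dien-1-amine; 2 methacrolein
Product: 5 (R)-4-(hydroxymethyl)-4-methylcyclohex-2-en-1-one, via cycloadduct aldehyde 3 (not isolated), via amino alcohol 4 (not isolated)
Conditions: the appropriate enantiomer of tetra(1-naphthyl)-TADDOL (20 mol %), toluene, −80 °C; then LiAlH4, Et2O, −78 °C to rt; then aq. HF, MeCN, rt
Reagents that add atoms: none
Why: A hydrogen-bond-catalysed Diels–Alder reaction of the aminosiloxydiene with methacrolein should set the C4 quaternary centre by face-selective approach to the diol-bound aldehyde, after which hydride reduction of the formyl group and HF-induced enol ether hydrolysis with β-elimination of dimethylamine unveil the enone.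

Step 2
Reactants: 5 (R)-4-(hydroxymethyl)-4-methylcyclohex-2-en-1-one
Product: 6 (R)-4-(hydroxymethyl)-2-iodo-4-methylcyclohex-2-en-1-one
Conditions: I2, pyridine, CH2Cl2, 0 °C to rt
Reagents that add atoms: iodine, II
Why: Pyridine-mediated α-iodination of the enone (conjugate addition, iodination of the enolate, elimination) is reliable for cyclohexenones, tolerates the free alcohol and creates no stereocentre.

Step 3
Reactants: 6 (R)-4-(hydroxymethyl)-2-iodo-4-methylcyclohex-2-en-1-one
Product: 7 methyl (R)-3-(hydroxymethyl)-3-methyl-6-oxocyclohex-1-ene-1-carboxylate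
Conditions: Pd(OAc)2 (5 mol %), PPh3, CO (1 atm), Et3N, MeOH/DMF, 60 °C
Reagents that add atoms: carbon monoxide, [C-]#[O+]; methanol, CO
Why: Palladium-catalysed methoxycarbonylation of the vinyl iodide (oxidative addition to zerovalent palladium, CO insertion, methanolysis) should give the alkylidene β-keto ester that carries C20 without touching C4.

Step 4
Reactants: 7 methyl (R)-3-(hydroxymethyl)-3-methyl-6-oxocyclohex-1-ene-1-carboxylate
Product: 8 methyl (R)-3-{[(bromomethyl)dimethylsilyl]oxymethyl}-3-methyl-6-oxocyclohex-1-ene-1-carboxylate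
Conditions: BrCH2SiMe2Cl, Et3N, DMAP (cat.), CH2Cl2, 0 °C
Reagents that add atoms: (bromomethyl)chlorodimethylsilane, C[Si](C)(Cl)CBr
Why: Silylation of the neopentyl primary alcohol installs the tether for a silicon-tethered radical cyclisation and forms no stereocentre.

Step 5
Reactants: 8 methyl (R)-3-{[(bromomethyl)dimethylsilyl]oxymethyl}-3-methyl-6-oxocyclohex-1-ene-1-carboxylate
Product: 9 cis-fused oxasilinane β-keto ester
Conditions: Bu3SnH (slow addition), AIBN (cat.), benzene, 80 °C
Reagents that add atoms: none
Why: Bromine abstraction gives an α-silyl radical that should cyclise 6-exo-trig onto C5, the β-carbon of the doubly activated alkene, and because the tether hangs from C19 the new C5–C6 bond forms cis to C19 (cis ring fusion), while C10 stays epimerisable.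

Step 6
Reactants: 9 cis-fused oxasilinane β-keto ester
Product: 11 19-hydroxy keto γ-lactone, via diol ester 10 (not isolated)
Conditions: KF, KHCO3, 30% H2O2, THF/MeOH, rt
Reagents that add atoms: hydrogen peroxide, OO
Why: Tamao oxidation converts the C6–Si bond into C6–OH and frees the C19 hydroxyl, and the C6 hydroxyl, cis to the equilibrating C10 ester, should close the cis-fused γ-lactone on C20.

Step 7
Reactants: 11 19-hydroxy keto γ-lactone
Product: 12 10-ethynyl keto γ-lactone
Conditions: TMS-EBX, Bu4NF, THF, −78 °C
Reagents that add atoms: 1-[(trimethylsilyl)ethynyl]-1,2-benziodoxol-3(1H)-one (TMS-EBX), C[Si](C)(C)C#CI1OC(=O)c2ccccc12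
Why: Electrophilic alkynylation of the β-keto lactone enolate with the ethynylbenziodoxolone released by fluoride should create quaternary C10 with the ethynyl group (C9, C11) entering trans to C6, the mode that keeps the γ-lactone cis-fused and avoids the axial C19 substituent.

Step 8
Reactants: 12 10-ethynyl keto γ-lactone
Product: 13 10-vinyl keto γ-lactone
Conditions: H2 (1 atm), Pd/CaCO3 poisoned with Pb(OAc)2, quinoline, EtOAc, rt
Reagents that add atoms: none
Why: Lindlar semihydrogenation stops at the terminal alkene and leaves ketone and lactone untouched.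

Step 9
Reactants: 13 10-vinyl keto γ-lactone
Product: 14 19-O-TBDPS keto γ-lactone
Conditions: TBDPSCl, imidazole, DMF, 40 °C
Reagents that add atoms: tert-butyl(chloro)diphenylsilane, CC(C)(C)[Si](Cl)(c1ccccc1)c1ccccc1
Why: Silylation protects the C19 hydroxyl as an ether that is stable to hydride, base and mild acid and is removed by fluoride at the end.

Step 10
Reactants: 14 19-O-TBDPS keto γ-lactone
Product: 15 ring A triol
Conditions: LiAlH4, THF, −78 to 0 °C
Reagents that add atoms: none
Why: In this hydride reduction the C1 ketone reacts first, by axial attack anti to the axial C20 substituent on C10, which should give the equatorial 1α-alcohol, and on warming the lactone is reduced to the C20 and C6 primary alcohols.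

Step 11
Reactants: 15 ring A triol
Product: 16 1,20-O-isopropylidene acetal
Conditions: 2,2-dimethoxypropane, PPTS (cat.), CH2Cl2, rt
Reagents that add atoms: 2,2-dimethoxypropane, COC(C)(C)OC
Why: Acetalisation under thermodynamic control should pick the 1,3-diol (O1 and O20) as a six-membered acetonide and leave the C6 hydroxyl free.

Step 12
Reactants: 16 1,20-O-isopropylidene acetal
Product: 17 6-O-acetyl acetonide
Conditions: Ac2O, pyridine, DMAP (cat.), CH2Cl2, rt
Reagents that add atoms: acetic anhydride, CC(=O)OC(C)=O
Why: DMAP-catalysed acetylation of the only free hydroxyl installs the C6 acetate of the target.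

Step 13
Reactants: 17 6-O-acetyl acetonide
Product: 18 1α,20-diol 6-acetate
Conditions: AcOH/THF/H2O 3:1:1, 45 °C
Reagents that add atoms: none
Why: Mild acid hydrolysis cleaves the acetonide while the acetate and the TBDPS ether survive.

Step 14
Reactants: 18 1α,20-diol 6-acetate; 19 (E)-penta-2,4-dienoic acid
Product: 20 20-O-pentadienoyl 1α-alcohol
Conditions: EDC·HCl, DMAP (cat.), CH2Cl2, 0 °C
Reagents that add atoms: none
Why: Carbodiimide (Steglich) esterification should acylate the primary C20 hydroxyl in preference to the hindered secondary C1 hydroxyl and so attach C7, C8, C14, C13 and C12.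

Step 15
Reactants: 20 20-O-pentadienoyl 1α-alcohol
Product: 21 trienyl diacetate
Conditions: Ac2O, Et3N, DMAP, CH2Cl2, rt
Reagents that add atoms: acetic anhydride, CC(=O)OC(C)=O
Why: DMAP-catalysed acetylation of the remaining secondary alcohol gives the 1α-acetate of the target.

Step 16
Reactants: 21 trienyl diacetate
Product: 22 spiro-δ-lactone cyclohexene
Conditions: BHT (cat.), 1,2-dichlorobenzene, 180 °C, sealed tube
Reagents that add atoms: none
Why: A thermal intramolecular Diels–Alder reaction of the dienoate (C8=C14–C13=C12) with the C9=C11 vinyl group closes the δ-lactone and ring C at once with regiochemistry fixed by the four-atom tether, and C9 should be set by passage of the diene over the small C1 acetoxy flank of ring A and not the C5 CH2OAc flank, while the two C8 epimers converge in step 17.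

Step 17
Reactants: 22 spiro-δ-lactone cyclohexene
Product: 24 8-chloro spiro lactone, via lithium dienolate 23 (not isolated)
Conditions: LiN(SiMe3)2, THF, −78 °C; then C2Cl6, −78 to −40 °C
Reagents that add atoms: hexachloroethane, ClC(Cl)(Cl)C(Cl)(Cl)Cl
Why: Kinetic deprotonation at the allylic α-position of the lactone (more acidic than the acetates) and electrophilic chlorination of the dienolate at C8 on the face of H9 should give the tertiary α-chloro lactone that serves as the radical precursor.

Step 18
Reactants: 24 8-chloro spiro lactone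
Product: 26 8-chloro cyclobutanone, via cyclobutaniminium triflate 25 (not isolated)
Conditions: CH3CONMe2, Tf2O, 2,4,6-collidine, ClCH2CH2Cl, reflux; then H2O, NaHCO3
Reagents that add atoms: N,N-dimethylacetamide, CC(=O)N(C)C; water, O
Why: In this keteniminium–alkene [2+2] cycloaddition the iminium carbon (C15) should bond to C14 so that positive charge builds at C13 away from the electron-poor C8, and the cis addition should occur on the face of ring C opposite to C10 and to the pseudoaxial C8 substituent, which sets C13 and C14 before hydrolysis to the ketone.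

Step 19
Reactants: 26 8-chloro cyclobutanone
Product: 27 bicyclo[3.2.1]octane keto lactone
Conditions: Bu3SnH (syringe pump), AIBN, benzene, 80 °C, high dilution
Reagents that add atoms: none
Why: Bu3Sn• abstracts the chlorine at C8 and the tertiary radical, stabilised by the C7 lactone carbonyl, adds 3-exo-trig to the adjacent strained C15 carbonyl; β-scission of the C14–C15 bond of the bicyclo[2.1.0] alkoxy radical then moves the acyl carbon from C14 to C8 and the C14 radical takes hydrogen from Bu3SnH. The closest known reaction type is the Dowd–Beckwith one-carbon ring expansion of ketones by a radical on the carbon attached to the α-position, which is established for fused cyclobutanones. Ring D (C8, C14, C13, C16, C15) is closed by this 3-exo addition and fragmentation as a cyclopentanone that grows out of the four-membered ring (C13, C14, C15, C16) by insertion of C8, and the same C8–C15 bond bridges ring C to the bicyclo[3.2.1]octane. The only new stereocentre, quaternary C8, is controlled by the cis-fused cyclobutanone, since C15 is held on one face of ring C at C14 and can reach the planar radical only from that face, which places C7 on the opposite face as in the target. The step needs the acyl shift to outrun direct reduction of the stabilised radical, and this is secured by the relief of cyclobutanone strain in the fragmentation together with slow addition of the hydride at high dilution. Regioselectivity is not in question because C15 is the only carbonyl 1,3 to the radical centre and the reverse shift would rebuild the four-membered ring.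

Step 20
Reactants: 27 bicyclo[3.2.1]octane keto lactone
Product: 29 19-O-TBDPS isodojaponin D, via Mannich base 28 (not isolated)
Conditions: (CH2O)n, PhNHMe·CF3CO2H, THF, 65 °C
Reagents that add atoms: paraformaldehyde (as formaldehyde), C=O
Why: In this Mannich-type α-methylenation the ketone can enolise only towards C16, so the iminium ion formed in the flask is captured there and N-methylaniline is eliminated to give the exocyclic enone (C17) under conditions that spare acetates and lactone.

Step 21
Reactants: 29 19-O-TBDPS isodojaponin D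
Product: 30 isodojaponin D
Conditions: HF·pyridine, THF, 0 °C to rt
Reagents that add atoms: none
Why: Fluoride-mediated desilylation frees the C19 hydroxyl while acetates, lactone and the enone are stable in the buffered acidic medium.

**Compound list**

1 | (E)-3-(tert-butyldimethylsilyloxy)-N,N-dimethylbuta-1,3-dien-1-amine | CN(C)/C=C/C(=C)O[Si](C)(C)C(C)(C)C | starting material
2 | methacrolein | CC(=C)C=O | starting material
3 | 2-(dimethylamino)-1-methyl-4-(tert-butyldimethylsilyloxy)cyclohex-3-ene-1-carbaldehyde, amino group cis to formyl | CN(C)[C@H]1C=C(O[Si](C)(C)C(C)(C)C)CC[C@@]1(C)C=O | intermediate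
4 | [2-(dimethylamino)-1-methyl-4-(tert-butyldimethylsilyloxy)cyclohex-3-en-1-yl]methanol | CN(C)[C@H]1C=C(O[Si](C)(C)C(C)(C)C)CC[C@@]1(C)CO | intermediate
5 | (R)-4-(hydroxymethyl)-4-methylcyclohex-2-en-1-one | O=C1C=C[C@](C)(CO)CC1 | intermediate
6 | (R)-4-(hydroxymethyl)-2-iodo-4-methylcyclohex-2-en-1-one | O=C1C(I)=C[C@](C)(CO)CC1 | intermediate
7 | methyl (R)-3-(hydroxymethyl)-3-methyl-6-oxocyclohex-1-ene-1-carboxylate | COC(=O)C1=C[C@](C)(CO)CCC1=O | intermediate
8 | methyl (R)-3-{[(bromomethyl)dimethylsilyl]oxymethyl}-3-methyl-6-oxocyclohex-1-ene-1-carboxylate | COC(=O)C1=C[C@](C)(CO[Si](C)(C)CBr)CCC1=O | intermediate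
9 | cis-fused oxasilinane β-keto ester (C1 ketone, C10 CO2Me, C5–CH2–SiMe2–O–CH2–C4 ring, C6 cis to C19) | COC(=O)[C@H]1C(=O)CC[C@@]2(C)CO[Si](C)(C)C[C@@H]12 | intermediate
10 | methyl 2,3-bis(hydroxymethyl)-3-methyl-6-oxocyclohexane-1-carboxylate, C20, C6 and C19 all cis | COC(=O)[C@H]1C(=O)CC[C@@](C)(CO)[C@H]1CO | intermediate
11 | cis-fused keto γ-lactone (C20 carbonyl–O–C6) with free 19-hydroxyl and C10–H | O=C1OC[C@@H]2[C@](C)(CO)CCC(=O)[C@H]12 | intermediate
12 | 10-ethynyl keto γ-lactone, ethynyl trans to C6 | C#C[C@@]12C(=O)OC[C@@H]1[C@](C)(CO)CCC2=O | intermediate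
13 | 10-vinyl keto γ-lactone | C=C[C@@]12C(=O)OC[C@@H]1[C@](C)(CO)CCC2=O | intermediate
14 | 19-O-TBDPS ether of 13 | C=C[C@@]12C(=O)OC[C@@H]1[C@](C)(CO[Si](c3ccccc3)(c3ccccc3)C(C)(C)C)CCC2=O | intermediate
15 | ring A triol: 1α-OH, 20-OH, 6-OH, 19-OTBDPS, 10-vinyl | C=C[C@]1(CO)[C@@H](O)CC[C@@](C)(CO[Si](c2ccccc2)(c2ccccc2)C(C)(C)C)[C@H]1CO | intermediate
16 | 1,20-O-isopropylidene acetal of 15 | C=C[C@]12COC(C)(C)O[C@H]1CC[C@@](C)(CO[Si](c3ccccc3)(c3ccccc3)C(C)(C)C)[C@H]2CO | intermediate
17 | 6-O-acetate of 16 | C=C[C@]12COC(C)(C)O[C@H]1CC[C@@](C)(CO[Si](c3ccccc3)(c3ccccc3)C(C)(C)C)[C@H]2COC(C)=O | intermediate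
18 | 1α,20-diol 6-acetate | C=C[C@]1(CO)[C@@H](O)CC[C@@](C)(CO[Si](c2ccccc2)(c2ccccc2)C(C)(C)C)[C@H]1COC(C)=O | intermediate
19 | (E)-penta-2,4-dienoic acid | OC(=O)/C=C/C=C | starting material
20 | 20-O-[(E)-penta-2,4-dienoyl] ester of 18 with free 1α-OH | C=C[C@]1(COC(=O)/C=C/C=C)[C@@H](O)CC[C@@](C)(CO[Si](c2ccccc2)(c2ccccc2)C(C)(C)C)[C@H]1COC(C)=O | intermediate
21 | 1α-acetate of 20 (cycloaddition precursor) | C=C[C@]1(COC(=O)/C=C/C=C)[C@@H](OC(C)=O)CC[C@@](C)(CO[Si](c2ccccc2)(c2ccccc2)C(C)(C)C)[C@H]1COC(C)=O | intermediate
22 | 7,20-spiro-δ-lactone fused to cyclohexene ring C (C13=C14), natural C9, drawn with 8-H cis to 9-H | C1=C[C@@H]2C(=O)OC[C@@]3([C@@H]2CC1)[C@@H](OC(C)=O)CC[C@@](C)(CO[Si](c4ccccc4)(c4ccccc4)C(C)(C)C)[C@H]3COC(C)=O | intermediate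
23 | lithium dienolate of 22 | C1=CC2=C(O[Li])OC[C@@]3([C@@H]2CC1)[C@@H](OC(C)=O)CC[C@@](C)(CO[Si](c4ccccc4)(c4ccccc4)C(C)(C)C)[C@H]3COC(C)=O | intermediate
24 | 8-chloro spiro lactone, Cl cis to 9-H | C1=C[C@]2(Cl)C(=O)OC[C@@]3([C@@H]2CC1)[C@@H](OC(C)=O)CC[C@@](C)(CO[Si](c4ccccc4)(c4ccccc4)C(C)(C)C)[C@H]3COC(C)=O | intermediate
25 | N,N-dimethylcyclobutaniminium triflate (C15=N on C14, C16 on C13) | C[N+](C)=C1C[C@@H]2CC[C@H]3[C@]4(COC(=O)[C@@]3(Cl)[C@H]12)[C@@H](OC(C)=O)CC[C@@](C)(CO[Si](c5ccccc5)(c5ccccc5)C(C)(C)C)[C@H]4COC(C)=O.[O-]S(=O)(=O)C(F)(F)F | intermediate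
26 | 8-chloro cyclobutanone: C15 ketone on C14, C16H2 on C13, four-membered ring cis-fused on the face of ring C opposite C10 | O=C1C[C@@H]2CC[C@H]3[C@]4(COC(=O)[C@@]3(Cl)[C@H]12)[C@@H](OC(C)=O)CC[C@@](C)(CO[Si](c5ccccc5)(c5ccccc5)C(C)(C)C)[C@H]4COC(C)=O | intermediate
27 | 15-oxo 7,20-lactone with the bicyclo[3.2.1]octane (C16H2), 1α,6-diacetate, 19-OTBDPS | C1C(=O)[C@]23C[C@H]1CC[C@H]2[C@]1(COC3=O)[C@@H](OC(C)=O)CC[C@@](C)(CO[Si](c4ccccc4)(c4ccccc4)C(C)(C)C)[C@H]1COC(C)=O | intermediate
28 | 16-[(N-methylanilino)methyl] derivative of 27, C16 epimers | CN(CC1C(=O)[C@]23C[C@H]1CC[C@H]2[C@]1(COC3=O)[C@@H](OC(C)=O)CC[C@@](C)(CO[Si](c4ccccc4)(c4ccccc4)C(C)(C)C)[C@H]1COC(C)=O)c5ccccc5 | intermediate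
29 | 19-O-TBDPS isodojaponin D | C=C1C(=O)[C@]23C[C@H]1CC[C@H]2[C@]1(COC3=O)[C@@H](OC(C)=O)CC[C@@](C)(CO[Si](c4ccccc4)(c4ccccc4)C(C)(C)C)[C@H]1COC(C)=O | intermediate
30 | isodojaponin D | C=C1C(=O)[C@]23C[C@H]1CC[C@H]2[C@]1(COC3=O)[C@@H](OC(C)=O)CC[C@@](C)(CO)[C@H]1COC(C)=O | target

**Totals and risks**

Total step count: 21. Longest linear sequence: 21 steps (from 1 and 2).

Steps most likely to fail, each with one fallback:

1. Step 19 (key step). The process at risk is hydrogen transfer to the stabilised C8 radical before the acyl shift, which gives plain dechlorination. Fallback: 26 is isomerised under atom-transfer conditions without a hydrogen donor (CuCl, tris(2-pyridylmethyl)amine, ClCH2CH2Cl, 80 °C). The C8 radical is formed reversibly by chlorine transfer to monovalent copper and can only rearrange, and the C14 radical is capped by chlorine to give the 14-chloro keto lactone F1. Radical dechlorination of F1 (Bu3SnH, AIBN, toluene, 110 °C) then gives 27, where the route is rejoined.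

2. Step 16. The process at risk is poor π-facial selectivity at C9 (the diene passing the C5 flank of ring A), besides thermal polymerisation of the dienoate. Fallback from 18: the primary C20 hydroxyl is silylated (Et3SiCl, imidazole, CH2Cl2) to the 20-O-triethylsilyl ether F2. The C1 hydroxyl is esterified with 19 (EDC·HCl, DMAP) to the 1-O-pentadienoate F3. Heating as in step 16 then runs the cycloaddition through a lactone trans-fused to ring A, in which the diene is anchored on the C1 side and C11 avoids the axial C20 group only in the orientation that gives the natural C9 configuration. This gives the 1,7-lactone F4. Desilylation (HF·pyridine) and acid-catalysed acyl transfer from the secondary O1 to the primary O20 (camphorsulfonic acid, toluene) should give the 1-hydroxy spiro lactone F5. Acetylation of F5 (Ac2O, DMAP) returns to 22.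

3. Step 18. The process at risk is sluggish or regiochemically reversed cycloaddition at the hindered, electron-poor alkene. Fallback from 24: dichloroketene generated from Cl3CCOCl and Zn/Cu couple (Et2O, ultrasound) is used, in which the small carbonyl carbon bonds to hindered C14 and the CCl2 end to C13, so that steric and electronic preferences coincide. This gives the dichlorocyclobutanone F6. Under the conditions of step 19 with excess Bu3SnH the two α-keto chlorines are removed and the ring expansion is triggered, which leads directly to 27.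

Further compounds
F1 | step 19 | 14-chloro derivative of 27 (Cl on the one-carbon bridge, syn to ring D) | C1C(=O)[C@]23[C@H](Cl)[C@H]1CC[C@H]2[C@]1(COC3=O)[C@@H](OC(C)=O)CC[C@@](C)(CO[Si](c4ccccc4)(c4ccccc4)C(C)(C)C)[C@H]1COC(C)=O
F2 | step 16 | 20-O-triethylsilyl ether of 18 | C=C[C@]1(CO[Si](CC)(CC)CC)[C@@H](O)CC[C@@](C)(CO[Si](c2ccccc2)(c2ccccc2)C(C)(C)C)[C@H]1COC(C)=O
F3 | step 16 | 1-O-[(E)-penta-2,4-dienoyl] ester of F2 | C=C[C@]1(CO[Si](CC)(CC)CC)[C@@H](OC(=O)/C=C/C=C)CC[C@@](C)(CO[Si](c2ccccc2)(c2ccccc2)C(C)(C)C)[C@H]1COC(C)=O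
F4 | step 16 | 1,7-lactone cycloadduct (δ-lactone through O1, C13=C14, 20-OTES) | C1=C[C@@H]2C(=O)O[C@H]3CC[C@@](C)(CO[Si](c4ccccc4)(c4ccccc4)C(C)(C)C)[C@@H](COC(C)=O)[C@]3(CO[Si](CC)(CC)CC)[C@@H]2CC1
F5 | step 16 | 1α-hydroxy 7,20-spiro lactone (deacetyl 22) | C1=C[C@@H]2C(=O)OC[C@@]3([C@@H]2CC1)[C@@H](O)CC[C@@](C)(CO[Si](c4ccccc4)(c4ccccc4)C(C)(C)C)[C@H]3COC(C)=O
F6 | step 18 | 8-chloro 16,16-dichlorocyclobutanone | O=C1C(Cl)(Cl)[C@@H]2CC[C@H]3[C@]4(COC(=O)[C@@]3(Cl)[C@H]12)[C@@H](OC(C)=O)CC[C@@](C)(CO[Si](c5ccccc5)(c5ccccc5)C(C)(C)C)[C@H]4COC(C)=O
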